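If radicals pair off as fast as J, the initiator, makes them, chains can be counted without seeing one. So the first speaker opened the meeting on blue and teal, two flasks of E, the monomer, with Z, a further species. D is monomer in chains.

| setting | ash | maple | blue | teal |
|---|---|---|---|---|
| E | 0.68 M | 0.68 M | 0.68 M | 0.68 M |
| Z | 0.204 M | 0.204 M | 0.204 M | 0.204 M |
| J | 1.1 mol% | 1.7 mol% | 0.79 mol% | 0.79 mol% |
| remark | run made earlier | run made earlier |  |  |
| time |  |  | 50 min | 30 min |

- ash (time / min: D / %, E / %): 4.00: 36.5, 53.6; 10.0: 63.4, 22.3; 20.0: 78.3, 5.5; 30.0: 81.6, 1.5; 40.0: 82.0, 0.3
- maple (time / min: D / %, E / %): 8.00: 64.4, 24.0; 15.0: 78.1, 6.8; 25.0: 83.6, 0.9; 30.0: 85.2, 0.1; 40.0: 84.9, 0.2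

(each reading ± 0.3 percentage points)

- the average divides the monomer in chains by the number of chains, living and dead together; two radicals that join make one chain
- the earlier runs do not show the number of chains; that part of a forecast is a guess

- which of the two ends with the longer chains by the average number of monomer units in a chain (living and dead chains, two that joined counted as one) ("neither" if they lie within 10 %) (blue / teal / neither)
- average number of monomer units in a chain (living and dead chains, two that joined counted as one) at the end, blue
- average number of monomer units in a chain (living and dead chains, two that joined counted as one) at the end, teal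

She tested the premise on the earlier readings. Between 10.0 min and 20.0 min, ash lost E with a first-order constant of 0.140 /min. Between 8.00 min and 15.0 min, maple gave 0.180 /min. Maple over ash is 1.29, and the root of the loadings is 1.24, so she read the two as close. That root is what a steady state of radicals gives when they are made in step with J and lost in pairs.

She then assumed that J decays slowly, which the runs do not show. Chains should then grow with the chain dose w, the loading of J times the time. Teal has w = 0.237 min and blue has 0.395 min, with the loading taken as a fraction. Length is D divided by chains.

A second speaker objected that D might differ between blue and teal. The first speaker answered that the D reading in ash rose by 0.4 percentage points from 30.0 min to 40.0 min, so late D in ash moved little. She therefore expected teal longer by a factor near 1.67, past the margin. She offered no absolute length, since the runs show no chain count.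

The forecaster said teal, with 750 for blue and 1150 for teal, arguing that “Initiator keeps making chains after monomer runs out”. His ratio is 1.53, which differs from hers.

    2 G → L (k = 1.00 × 10⁶ /M/s)
    E + G → D + G, rate k2*[G]*[E] (k = 3.05 × 10⁵ /M/min)
    E + X → G + D (k = 21600 /M/s)
    J → 2 X (k = 0.00133 /min)
    Z + E → Q (k = 0.189 /M/min)

Blue ends at 1590 and teal at 2550, so teal is longer, as forecast, with both forecast values low. Scaling teal by w and D gives 1570 for blue. For a neighbour flask, which is teal with 0.32 mol% of J, it gives 5550, and that flask stands at 5540. In teal, E fell from 14.7 % to 2.46 % between 15.0 min and 30.0 min, while L, the joined chains, rose from 1.06 × 10⁻⁴ M to 2.10 × 10⁻⁴ M. In blue, E fell from 4.45 % to 0.222 % between 25.0 min and 50.0 min, D went from 77.2 % to 80.9 %, and L reached twice its earlier value, 3.45 × 10⁻⁴ M.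

The readings are simulated for substances that don't exist; scatter was added.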